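**Retrosynthetic overview**

- Ring C is the only ring to be made and is closed last (O1–C2): acid removes the MOM groups and an ortho hydroxyl adds 6-endo to a diethylamino enone with loss of the amine. The enone comes from the ynone and Et2NH.
- The strategy rests on C4: it is a lone carbonyl carbon between C4a of the fully substituted ring A and C3 of ring C, so it is taken from carbon monoxide. C4a–C4 and C4–C3 are formed together by carbonylative Sonogashira coupling of a hexasubstituted ring A iodide, CO and the ring B arylacetylene.
- The ring A iodide comes from phloroglucinol by tris-MOM protection and three MOM-directed ortho-lithiations (twice borylation/oxidation/O-methylation, then iodination). Its substituents (OMOM, OMe, OMOM, OMe, OMOM) are mirror-symmetric about the C–I axis, so closure through either ortho oxygen gives the same 5,7-dihydroxy-6,8-dimethoxy pattern.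
- The ring B alkyne comes from 2,3-dimethoxybenzaldehyde by Ohira–Bestmann homologation. Rings A and B are bought, not built.

Key step: step 8

Assumption: the diethylamine adduct of the ynone is drawn as its E isomer (nitrogen and carbonyl on opposite sides of the C=C bond), the geometry usual for secondary-amine adducts of ynones; this geometry is lost at ring closure and does not affect the outcome.

**Route**

Step 1
Reactants: 1 phloroglucinol (benzene-1,3,5-triol)
Product: 2 1,3,5-tris(methoxymethoxy)benzene
Conditions: MOMCl, i-Pr2NEt, CH2Cl2, 0 °C → rt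
Reagents that add atoms: chloromethyl methyl ether (MOMCl), COCCl
Why: O-alkylation of the three phenols by the reactive α-chloro ether under amine base (Williamson-type MOM protection) should give the tris-acetal, which also provides the directing groups for the later metalations.

Step 2
Reactants: 2 1,3,5-tris(methoxymethoxy)benzene
Product: 5 2,4,6-tris(methoxymethoxy)phenol, via aryllithium 3 (not isolated), via dimethyl arylboronate 4 (not isolated)
Conditions: n-BuLi, THF, 0 °C; B(OMe)3, −78 °C → rt; 30% H2O2, aq NaOH, 0 °C
Reagents that add atoms: n-butyllithium, CCCC[Li] (lithium of 3 only); trimethyl borate, COB(OC)OC (boron group of 4 only); hydrogen peroxide, OO (the new phenol oxygen of 5)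
Why: Directed ortho-metalation at a C–H flanked by two chelating MOM ethers (all three ring positions are equivalent), borate trapping and alkaline peroxide oxidation with 1,2-aryl shift from boron to oxygen should deliver the phenol as the only possible isomer.

Step 3
Reactants: 5 2,4,6-tris(methoxymethoxy)phenol
Product: 6 2-methoxy-1,3,5-tris(methoxymethoxy)benzene
Conditions: MeI, K2CO3, DMF, rt
Reagents that add atoms: iodomethane, CI
Why: Williamson O-methylation of the only free phenol, with no other nucleophilic or acidic site present.

Step 4
Reactants: 6 2-methoxy-1,3,5-tris(methoxymethoxy)benzene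
Product: 9 3-methoxy-2,4,6-tris(methoxymethoxy)phenol, via aryllithium 7 (not isolated), via dimethyl arylboronate 8 (not isolated)
Conditions: n-BuLi, THF, 0 °C; B(OMe)3, −78 °C → rt; 30% H2O2, aq NaOH, 0 °C (degassed, brief)
Reagents that add atoms: n-butyllithium, CCCC[Li] (lithium of 7 only); trimethyl borate, COB(OC)OC (boron group of 8 only); hydrogen peroxide, OO (the new phenol oxygen of 9)
Why: A second MOM-directed ortho-lithiation at one of the two equivalent remaining C–H positions, each lying between two MOM ethers, followed by the same borylation–oxidation, should introduce the fifth ring oxygen.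

Step 5
Reactants: 9 3-methoxy-2,4,6-tris(methoxymethoxy)phenol
Product: 10 2,4-dimethoxy-1,3,5-tris(methoxymethoxy)benzene
Conditions: MeI, K2CO3, DMF, rt
Reagents that add atoms: iodomethane, CI
Why: Williamson O-methylation of the single phenol, run directly on the crude, air-sensitive phenol to cap it as the stable ether.

Step 6
Reactants: 10 2,4-dimethoxy-1,3,5-tris(methoxymethoxy)benzene
Product: 12 1-iodo-3,5-dimethoxy-2,4,6-tris(methoxymethoxy)benzene, via aryllithium 11 (not isolated)
Conditions: n-BuLi, THF, 0 °C; I2, THF, −78 °C → rt
Reagents that add atoms: n-butyllithium, CCCC[Li] (lithium of 11 only); iodine, II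
Why: Directed ortho-lithiation of the last ring C–H (between two MOM ethers) and iodinolysis of the aryllithium should give the hexasubstituted iodide without exposing the oxidation-prone pentaoxygenated ring to electrophilic iodinating agents.

Step 7
Reactants: 13 2,3-dimethoxybenzaldehyde
Product: 14 1-ethynyl-2,3-dimethoxybenzene
Conditions: dimethyl (1-diazo-2-oxopropyl)phosphonate, K2CO3, MeOH, 0 °C → rt
Reagents that add atoms: dimethyl (1-diazo-2-oxopropyl)phosphonate (Ohira–Bestmann reagent), COP(=O)(OC)C(=[N+]=[N-])C(C)=O
Why: One-carbon homologation of the aldehyde to the terminal alkyne by the diazomethylphosphonate generated in the flask (Ohira–Bestmann variant of the Seyferth–Gilbert reaction), under mild carbonate base that leaves the aryl methyl ethers untouched.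

Step 8
Reactants: 12 1-iodo-3,5-dimethoxy-2,4,6-tris(methoxymethoxy)benzene; 14 1-ethynyl-2,3-dimethoxybenzene; 15 carbon monoxide
Product: 16 1-[3,5-dimethoxy-2,4,6-tris(methoxymethoxy)phenyl]-3-(2,3-dimethoxyphenyl)prop-2-yn-1-one
Conditions: PdCl2(PPh3)2 (5 mol %), CuI (2 mol %), Et3N, THF, CO (10 bar), 60 °C, slow addition of 14, air excluded
Reagents that add atoms: carbon monoxide, [C-]#[O+]
Why: This is a carbonylative Sonogashira coupling, the known three-component route from aryl iodides, CO and terminal alkynes to aryl ynones: zerovalent palladium (formed in the flask from PdCl2(PPh3)2) inserts into the C–I bond of 12, CO coordinates and undergoes migratory insertion to the aroyl–palladium species (C4a–C4), the copper acetylide made from 14, CuI and Et3N transmetalates, and reductive elimination forms C4–C3. No ring closes and no stereocentre is created in this step. The selectivity required is carbonylative over direct alkynylation: the aryl group on divalent palladium is flanked by two MOM ethers, which slows acetylide transfer to it, whereas migration of this electron-rich aryl group onto CO relieves the crowding, and CO pressure together with slow addition of the alkyne keeps the acyl pathway ahead. Chemoselectivity is not in question, since the C–I bond is the sole bond of 12 that zerovalent palladium can enter and the MOM and methyl ethers are spectators. A low loading of monovalent copper and exclusion of air hold back oxidative dimerisation of the alkyne.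

Step 9
Reactants: 16 1-[3,5-dimethoxy-2,4,6-tris(methoxymethoxy)phenyl]-3-(2,3-dimethoxyphenyl)prop-2-yn-1-one
Product: 17 (E)-3-(diethylamino)-3-(2,3-dimethoxyphenyl)-1-[3,5-dimethoxy-2,4,6-tris(methoxymethoxy)phenyl]prop-2-en-1-one
Conditions: Et2NH, EtOH, rt
Reagents that add atoms: diethylamine, CCNCC
Why: Aza-Michael addition of the secondary amine to the activated ynone should give the vinylogous amide, which marks the β-carbon (future C2) as the only electrophilic site and so rules out later 5-exo closure to an aurone.

Step 10
Reactants: 17 (E)-3-(diethylamino)-3-(2,3-dimethoxyphenyl)-1-[3,5-dimethoxy-2,4,6-tris(methoxymethoxy)phenyl]prop-2-en-1-one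
Product: 19 5,7-dihydroxy-6,8,2',3'-tetramethoxyflavone, via trihydroxy enaminone 18 (not isolated)
Conditions: conc. HCl (excess), MeOH, 50 °C
Reagents that add atoms: none
Why: Acid methanolysis of the three phenolic MOM acetals frees the hydroxyls, and either of the two equivalent ortho hydroxyls then attacks the β-carbon of the protonated vinylogous amide (6-endo addition–elimination with loss of diethylamine) to close pyranone ring C; the symmetry of ring A allows one flavone only, and a Wessely–Moser-type ring opening and reclosure would be degenerate.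

**Compound list**

1 | phloroglucinol (benzene-1,3,5-triol) | Oc1cc(O)cc(O)c1 | starting material
2 | 1,3,5-tris(methoxymethoxy)benzene | COCOc1cc(OCOC)cc(OCOC)c1 | intermediate
3 | [2,4,6-tris(methoxymethoxy)phenyl]lithium | [Li]c1c(OCOC)cc(OCOC)cc1OCOC | intermediate
4 | dimethyl [2,4,6-tris(methoxymethoxy)phenyl]boronate | COB(OC)c1c(OCOC)cc(OCOC)cc1OCOC | intermediate
5 | 2,4,6-tris(methoxymethoxy)phenol | Oc1c(OCOC)cc(OCOC)cc1OCOC | intermediate
6 | 2-methoxy-1,3,5-tris(methoxymethoxy)benzene | COc1c(OCOC)cc(OCOC)cc1OCOC | intermediate
7 | [3-methoxy-2,4,6-tris(methoxymethoxy)phenyl]lithium | [Li]c1c(OCOC)c(OC)c(OCOC)cc1OCOC | intermediate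
8 | dimethyl [3-methoxy-2,4,6-tris(methoxymethoxy)phenyl]boronate | COB(OC)c1c(OCOC)c(OC)c(OCOC)cc1OCOC | intermediate
9 | 3-methoxy-2,4,6-tris(methoxymethoxy)phenol | Oc1c(OCOC)c(OC)c(OCOC)cc1OCOC | intermediate
10 | 2,4-dimethoxy-1,3,5-tris(methoxymethoxy)benzene | COc1c(OCOC)c(OC)c(OCOC)cc1OCOC | intermediate
11 | [3,5-dimethoxy-2,4,6-tris(methoxymethoxy)phenyl]lithium | [Li]c1c(OCOC)c(OC)c(OCOC)c(OC)c1OCOC | intermediate
12 | 1-iodo-3,5-dimethoxy-2,4,6-tris(methoxymethoxy)benzene | COCOc1c(I)c(OCOC)c(OC)c(OCOC)c1OC | intermediate
13 | 2,3-dimethoxybenzaldehyde | COc1cccc(C=O)c1OC | starting material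
14 | 1-ethynyl-2,3-dimethoxybenzene | C#Cc1cccc(OC)c1OC | intermediate
15 | carbon monoxide | [C-]#[O+] | starting material
16 | 1-[3,5-dimethoxy-2,4,6-tris(methoxymethoxy)phenyl]-3-(2,3-dimethoxyphenyl)prop-2-yn-1-one | COCOc1c(OC)c(OCOC)c(C(=O)C#Cc2cccc(OC)c2OC)c(OCOC)c1OC | intermediate
17 | (E)-3-(diethylamino)-3-(2,3-dimethoxyphenyl)-1-[3,5-dimethoxy-2,4,6-tris(methoxymethoxy)phenyl]prop-2-en-1-one | CCN(CC)/C(=C/C(=O)c1c(OCOC)c(OC)c(OCOC)c(OC)c1OCOC)c1cccc(OC)c1OC | intermediate
18 | (E)-3-(diethylamino)-3-(2,3-dimethoxyphenyl)-1-(2,4,6-trihydroxy-3,5-dimethoxyphenyl)prop-2-en-1-one | CCN(CC)/C(=C/C(=O)c1c(O)c(OC)c(O)c(OC)c1O)c1cccc(OC)c1OC | intermediate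
19 | 5,7-dihydroxy-6,8,2',3'-tetramethoxyflavone | COc1cccc(-c2cc(=O)c3c(O)c(OC)c(O)c(OC)c3o2)c1OC | target

**Step count**

Total step count: 10. Longest linear sequence: 9 steps (steps 1–6 and 8–10, from phloroglucinol); the alkyne branch is step 7.

**Steps most likely to fail**

1. Step 8. Direct, non-carbonylative alkynylation may outrun CO insertion, oxidative addition into the electron-rich, doubly ortho-substituted C–I bond may be sluggish, or the alkyne may dimerise oxidatively. Fallback without palladium or CO, setting out from 10 and 14 and returning at 16: compound 10 is lithiated as in step 6 (n-BuLi, THF, 0 °C, giving aryllithium 11) and quenched with DMF to give 3,5-dimethoxy-2,4,6-tris(methoxymethoxy)benzaldehyde F1. Alkyne 14 is deprotonated with n-BuLi (THF, −78 °C) to lithium (2,3-dimethoxyphenyl)acetylide F2, which should add to F1 to give racemic 1-[3,5-dimethoxy-2,4,6-tris(methoxymethoxy)phenyl]-3-(2,3-dimethoxyphenyl)prop-2-yn-1-ol F3 after NH4Cl quench. Oxidation of the propargylic alcohol with Dess–Martin periodinane (NaHCO3, CH2Cl2, rt) should then give ynone 16.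

2. Step 4. The very electron-rich phenoxide may be over-oxidised to quinone-type material under alkaline peroxide, or metalation next to the new methoxy group may be incomplete. Fallback setting out from 2 and returning at 10, which bypasses steps 2–5: dibromination with NBS (2 equiv, CH2Cl2, 0 °C) should give 2,4-dibromo-1,3,5-tris(methoxymethoxy)benzene F4. Copper-mediated double methoxylation (NaOMe, CuBr, DMF–MeOH, 110 °C, Ullmann-type ether synthesis) should then replace both bromines by methoxy groups to give 10.

3. Step 10. Hydrolysis of the vinylogous amide may outpace ring closure, or closure may stall after only partial loss of the MOM groups, leaving open-chain material. Fallback setting out from 17 and returning at 19: 17 is treated with aqueous HCl in THF at rt so that the vinylogous amide is deliberately hydrolysed and the MOM groups are cleaved, giving 1-(2,4,6-trihydroxy-3,5-dimethoxyphenyl)-3-(2,3-dimethoxyphenyl)propane-1,3-dione F5. Cyclodehydration with catalytic H2SO4 in AcOH at 100 °C, the classical closure of ortho-hydroxyaryl 1,3-diketones, should then give 19.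

**Further compounds**

F1 | step 8 | 3,5-dimethoxy-2,4,6-tris(methoxymethoxy)benzaldehyde | O=Cc1c(OCOC)c(OC)c(OCOC)c(OC)c1OCOC
F2 | step 8 | lithium (2,3-dimethoxyphenyl)acetylide | [Li]C#Cc1cccc(OC)c1OC
F3 | step 8 | 1-[3,5-dimethoxy-2,4,6-tris(methoxymethoxy)phenyl]-3-(2,3-dimethoxyphenyl)prop-2-yn-1-ol (racemic) | OC(C#Cc1cccc(OC)c1OC)c1c(OCOC)c(OC)c(OCOC)c(OC)c1OCOC
F4 | step 4 | 2,4-dibromo-1,3,5-tris(methoxymethoxy)benzene | COCOc1cc(OCOC)c(Br)c(OCOC)c1Br
F5 | step 10 | 1-(2,4,6-trihydroxy-3,5-dimethoxyphenyl)-3-(2,3-dimethoxyphenyl)propane-1,3-dione | COc1cccc(C(=O)CC(=O)c2c(O)c(OC)c(O)c(OC)c2O)c1OC
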